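Target → (MOM removal) → furan C2–O bond made by the C2' phenoxide displacing methylsulfanyl at chromone C2 → ring D hydroquinone → quinone → 2'-hydroxy-5'-methoxy-2-(methylsulfanyl)isoflavone.
The strategy rests on ring D (C1'–C6', C1' on chromone C3): para oxygens on C2' and C5' with C3'/C4' inside a 2,2-dimethyldihydropyran. This is the 4-alkoxyphenol pattern of a Dötz benzannulation, with the carbene carbon becoming C5', the enol-ether carbons C4'/C3', a CO ligand C2' and the alkyne carbons C1'/C6'.
Alkyne partner: 3-ethynyl-2-(methylsulfanyl)chromone from the ring A acetophenone (CS2, MeI, C3 iodination, Sonogashira). The acetophenone comes from 2,4,6-trihydroxyacetophenone through its symmetric 4-O-benzyl ether, which fixes where the ring A dihydropyran closes.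
Carbene partner: acrolein + isobutene (hetero-Diels–Alder), vinylic lithiation, Cr(CO)6, MeOTf.
Ring order: ring A dihydropyran → chromone pyranone ring → ring D by benzannulation (its dihydropyran arrives with the carbene) → furan ring.

Key step: step 13

Remarks: the target has no stereocenter, so no step needs stereocontrol. Numbering: chromone O1, C2, C3, C4 (C=O), C4a, C5 to C8, C8a; ring D C1' to C6' with C1' on C3. "Ring A chromone" means a chromen-4-one carrying a 2,2-dimethyl-3,4-dihydro-2H-pyran fused through its oxygen at C5 and its CH2 at C6, plus a 3-methylbut-2-enyl (prenyl) group at C8.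

Step 1
Reactants: 1 2,4,6-trihydroxyacetophenone
Product: 2 1-[4-(benzyloxy)-2,6-dihydroxyphenyl]ethanone
Conditions: BnBr (1.0 equiv), K2CO3, DMF, 0 °C to rt
Reagents that add atoms: benzyl bromide, BrCc1ccccc1
Why: Williamson etherification; the 4-OH is the most acidic hydroxyl and the only one not hydrogen-bonded to the acetyl group, so one equivalent of bromide should give the symmetric 4-ether.

Step 2
Reactants: 2 1-[4-(benzyloxy)-2,6-dihydroxyphenyl]ethanone; 3 3-methylbut-2-enal
Product: 4 1-[5-(benzyloxy)-7-hydroxy-2,2-dimethyl-2H-chromen-8-yl]ethanone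
Conditions: 3 (1.2 equiv), ethylenediammonium diacetate (10 mol %), xylene, reflux
Reagents that add atoms: none
Why: Amine-catalysed chromenylation (Knoevenagel-type condensation at the ring carbon ortho to OH, then oxa-6π electrocyclization); with the 4-oxygen benzylated and both ortho sites equivalent, only the 8-acetyl chromene can form.

Step 3
Reactants: 4 1-[5-(benzyloxy)-7-hydroxy-2,2-dimethyl-2H-chromen-8-yl]ethanone
Product: 5 1-(5,7-dihydroxy-2,2-dimethyl-3,4-dihydro-2H-chromen-8-yl)ethanone
Conditions: H2 (1 atm), Pd/C (10 wt %), EtOAc/MeOH, rt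
Reagents that add atoms: none
Why: Catalytic hydrogenation should saturate the C3–C4 styrenic alkene and hydrogenolyse the benzyl ether in one operation, the hydrogen-bonded aryl ketone being inert under these mild conditions.

Step 4
Reactants: 5 1-(5,7-dihydroxy-2,2-dimethyl-3,4-dihydro-2H-chromen-8-yl)ethanone; 6 1-bromo-3-methylbut-2-ene (prenyl bromide)
Product: 7 1-[5,7-dihydroxy-2,2-dimethyl-6-(3-methylbut-2-en-1-yl)-3,4-dihydro-2H-chromen-8-yl]ethanone
Conditions: 6 (1.1 equiv), DBU (1.2 equiv), THF, 0 °C to rt
Reagents that add atoms: none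
Why: Nuclear C-prenylation of an acylphloroglucinol monoether; C6 is the only free ring carbon and lies between two hydroxyls, so the ambident phenolate should alkylate there, with O-alkylation as the competing path.

Step 5
Reactants: 7 1-[5,7-dihydroxy-2,2-dimethyl-6-(3-methylbut-2-en-1-yl)-3,4-dihydro-2H-chromen-8-yl]ethanone
Product: 8 1-[7-hydroxy-5-(methoxymethoxy)-2,2-dimethyl-6-(3-methylbut-2-en-1-yl)-3,4-dihydro-2H-chromen-8-yl]ethanone
Conditions: MOMCl (1.1 equiv), i-Pr2NEt, CH2Cl2, 0 °C
Reagents that add atoms: chloromethyl methyl ether, COCCl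
Why: O-alkylation to the acetal; the C7 hydroxyl is held in a hydrogen bond to the acetyl carbonyl, so the free C5 hydroxyl should react selectively.

Step 6
Reactants: 8 1-[7-hydroxy-5-(methoxymethoxy)-2,2-dimethyl-6-(3-methylbut-2-en-1-yl)-3,4-dihydro-2H-chromen-8-yl]ethanone
Product: 9 ring A 4-hydroxy-2H-chromene-2-thione with 7-(methoxymethoxy)
Conditions: KOt-Bu (3.2 equiv), CS2 (2 equiv), THF, 0 °C to rt; then cold aq. citric acid to pH 3
Reagents that add atoms: carbon disulfide, S=C=S
Why: Claisen-type dithiocarboxylation of the ketone enolate followed by ring closure of the phenol onto the dithioacid carbon with loss of hydrosulfide, the standard entry to 2-alkylthiochromones from 2-hydroxyacetophenones.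

Step 7
Reactants: 9 ring A 4-hydroxy-2H-chromene-2-thione with 7-(methoxymethoxy)
Product: 10 ring A chromone with 7-(methoxymethoxy) and 2-(methylsulfanyl)
Conditions: MeI (1.05 equiv), K2CO3, acetone, rt
Reagents that add atoms: iodomethane, CI
Why: S-alkylation of the soft thione sulfur should give the 2-(methylsulfanyl)chromen-4-one tautomer rather than the O-methyl ether.

Step 8
Reactants: 10 ring A chromone with 7-(methoxymethoxy) and 2-(methylsulfanyl)
Product: 11 3-iodo derivative of 10
Conditions: NIS (1.1 equiv), MeCN, 0 °C to rt, dark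
Reagents that add atoms: N-iodosuccinimide, O=C1CCC(=O)N1I
Why: Electrophilic iodination at C3, the nucleophilic α-carbon of the push–pull O,S-ketene acetal enone; ring A has no free position and the isolated trisubstituted alkene is much less nucleophilic when no protic nucleophile is present.

Step 9
Reactants: 11 3-iodo derivative of 10; 12 ethynyltrimethylsilane
Product: 13 3-[(trimethylsilyl)ethynyl] derivative of 10
Conditions: 12 (1.5 equiv), Pd(PPh3)2Cl2 (5 mol %), CuI (10 mol %), Et3N, THF, 40 °C
Reagents that add atoms: none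
Why: Sonogashira coupling at the vinylic C3–I bond; a tertiary amine base avoids amine addition at C2 and the thioether is tolerated.

Step 10
Reactants: 13 3-[(trimethylsilyl)ethynyl] derivative of 10
Product: 14 ring A chromone with 3-ethynyl, 7-(methoxymethoxy) and 2-(methylsulfanyl)
Conditions: Bu4NF (1.1 equiv), AcOH (1.2 equiv), THF, 0 °C
Reagents that add atoms: none
Why: Fluoride-induced protodesilylation of the alkynylsilane; acetic acid buffering keeps oxygen nucleophiles from adding to the electrophilic C2.

Step 11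
Reactants: 15 acrolein; 16 isobutene
Product: 17 2,2-dimethyl-3,4-dihydro-2H-pyran
Conditions: 16 (excess), hydroquinone (cat.), neat, sealed autoclave, 190 °C
Reagents that add atoms: none
Why: Thermal inverse-electron-demand hetero-Diels–Alder reaction with acrolein as the 1-oxadiene; oxygen bonds to the more substituted alkene carbon, which gives the 2,2-dimethyl regioisomer.

Step 12
Reactants: 17 2,2-dimethyl-3,4-dihydro-2H-pyran; 18 chromium hexacarbonyl
Product: 21 pentacarbonyl[(6,6-dimethyl-5,6-dihydro-4H-pyran-2-yl)(methoxy)methylidene]chromium, via 6-lithio-2,2-dimethyl-3,4-dihydro-2H-pyran 19 (not isolated), via lithium acylpentacarbonylchromate 20 (not isolated)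
Conditions: t-BuLi (1.1 equiv), THF/pentane, −78 to 0 °C; Cr(CO)6, Et2O, 0 °C to rt; solvent exchange; MeOTf, CH2Cl2, 0 °C
Reagents that add atoms: methyl trifluoromethanesulfonate, COS(=O)(=O)C(F)(F)F
Why: Fischer carbene synthesis by vinylic lithiation next to the ring oxygen, addition of the vinyllithium to a CO ligand and O-methylation of the acylchromate.

Step 13
Reactants: 14 ring A chromone with 3-ethynyl, 7-(methoxymethoxy) and 2-(methylsulfanyl); 21 pentacarbonyl[(6,6-dimethyl-5,6-dihydro-4H-pyran-2-yl)(methoxy)methylidene]chromium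
Product: 23 ring A chromone with 7-(methoxymethoxy), 2-(methylsulfanyl) and 3-(5-hydroxy-8-methoxy-2,2-dimethyl-3,4-dihydro-2H-chromen-6-yl), the 2'-hydroxy-5'-methoxy isoflavone, via tricarbonylchromium arene complex 22 (not isolated)
Conditions: 21 (1.3 equiv), degassed THF (0.05 M), 55 °C, argon; then air, EtOAc, rt
Reagents that add atoms: none
Why: Thermal loss of one CO from 21 opens a site on zerovalent chromium, alkyne 14 inserts with its CH carbon bonding to the carbene carbon (C5'–C6'), CO insertion into the resulting vinylcarbene gives a chromium-bound dienylketene (C1'–C2'), and after ring closure tautomerization gives the phenol, first as the arene Cr(CO)3 complex 22, which air demetalates. The closest known reaction type is the Dötz benzannulation of alkenyl(methoxy)carbene pentacarbonylchromium complexes, including those of cyclic enol ethers, with terminal aryl- and alkenylacetylenes to give 4-methoxyphenols. Ring D closes by 6π electrocyclization of the dienylketene, the ketene carbon bonding to C3 of the dihydropyran (C2'–C3'), a six-membered carbocyclic closure. No stereocenter is formed. The step needs regioselective alkyne insertion, which the size difference between hydrogen and the chromon-3-yl group should secure by placing the chromone next to the CO-derived carbon, and it needs benzannulation to win over five-ring formation, which an alkenyl carbene on chromium in THF at moderate temperature favours.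

Step 14
Reactants: 23 the 2'-hydroxy-5'-methoxy isoflavone
Product: 24 ring A chromone with 7-(methoxymethoxy), 2-(methylsulfanyl) and 3-(2,2-dimethyl-5,8-dioxo-3,4,5,8-tetrahydro-2H-chromen-6-yl), the ring D quinone
Conditions: (NH4)2Ce(NO3)6 (2.2 equiv), MeCN/H2O 4:1, 0 °C, 10 min
Reagents that add atoms: water, O
Why: Oxidative demethylation of a 4-methoxyphenol by tetravalent cerium, in which water adds at C5' and methanol leaves; the trioxygenated ring D should be oxidized far more readily than the vinylogous thioester sulfur or the prenyl alkene.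

Step 15
Reactants: 24 the ring D quinone
Product: 26 7-O-methoxymethyl ether of the target, via ring D hydroquinone 25 (not isolated)
Conditions: Na2S2O4, THF/H2O, rt, argon; then K2CO3, 50 °C
Reagents that add atoms: none
Why: Dithionite reduction of the quinone, then intramolecular addition–elimination in which the C2' phenoxide attacks chromone C2 and expels methanethiolate (five-membered furan closure at a vinylogous thioester); the C5' hydroxyl cannot reach C2.

Step 16
Reactants: 26 7-O-methoxymethyl ether of the target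
Product: 27 CNP0081329.0 (target)
Conditions: HCl (3 M aq.), MeOH, 40 °C, stopped at full conversion
Reagents that add atoms: none
Why: Acid-catalysed acetal cleavage frees the C7 hydroxyl; the mild temperature and short reaction time should keep the neighbouring prenyl group from cyclizing onto it.

Compound list
1 | 2,4,6-trihydroxyacetophenone | CC(=O)c1c(O)cc(O)cc1O | starting material
2 | 1-[4-(benzyloxy)-2,6-dihydroxyphenyl]ethanone | CC(=O)c1c(O)cc(OCc2ccccc2)cc1O | intermediate
3 | 3-methylbut-2-enal | CC(C)=CC=O | starting material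
4 | 1-[5-(benzyloxy)-7-hydroxy-2,2-dimethyl-2H-chromen-8-yl]ethanone | CC(=O)c1c(O)cc(OCc2ccccc2)c2C=CC(C)(C)Oc12 | intermediate
5 | 1-(5,7-dihydroxy-2,2-dimethyl-3,4-dihydro-2H-chromen-8-yl)ethanone | CC(=O)c1c(O)cc(O)c2CCC(C)(C)Oc12 | intermediate
6 | 1-bromo-3-methylbut-2-ene (prenyl bromide) | CC(C)=CCBr | starting material
7 | 1-[5,7-dihydroxy-2,2-dimethyl-6-(3-methylbut-2-en-1-yl)-3,4-dihydro-2H-chromen-8-yl]ethanone | CC(=O)c1c(O)c(CC=C(C)C)c(O)c2CCC(C)(C)Oc12 | intermediate
8 | 1-[7-hydroxy-5-(methoxymethoxy)-2,2-dimethyl-6-(3-methylbut-2-en-1-yl)-3,4-dihydro-2H-chromen-8-yl]ethanone | CC(=O)c1c(O)c(CC=C(C)C)c(OCOC)c2CCC(C)(C)Oc12 | intermediate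
9 | ring A 4-hydroxy-2H-chromene-2-thione with 7-(methoxymethoxy) | Oc1cc(=S)oc2c(CC=C(C)C)c(OCOC)c3CCC(C)(C)Oc3c12 | intermediate
10 | ring A chromone with 7-(methoxymethoxy) and 2-(methylsulfanyl) | CSc1oc2c(CC=C(C)C)c(OCOC)c3CCC(C)(C)Oc3c2c(=O)c1 | intermediate
11 | 3-iodo derivative of 10 | CSc1oc2c(CC=C(C)C)c(OCOC)c3CCC(C)(C)Oc3c2c(=O)c1I | intermediate
12 | ethynyltrimethylsilane | C#C[Si](C)(C)C | starting material
13 | 3-[(trimethylsilyl)ethynyl] derivative of 10 | CSc1oc2c(CC=C(C)C)c(OCOC)c3CCC(C)(C)Oc3c2c(=O)c1C#C[Si](C)(C)C | intermediate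
14 | ring A chromone with 3-ethynyl, 7-(methoxymethoxy) and 2-(methylsulfanyl) | C#Cc1c(SC)oc2c(CC=C(C)C)c(OCOC)c3CCC(C)(C)Oc3c2c1=O | intermediate
15 | acrolein | C=CC=O | starting material
16 | isobutene | CC(C)=C | starting material
17 | 2,2-dimethyl-3,4-dihydro-2H-pyran | CC1(C)CCC=CO1 | intermediate
18 | chromium hexacarbonyl | O=C=[Cr](=C=O)(=C=O)(=C=O)(=C=O)=C=O | starting material
19 | 6-lithio-2,2-dimethyl-3,4-dihydro-2H-pyran | [Li]C1=CCCC(C)(C)O1 | intermediate
20 | lithium acylpentacarbonylchromate of the dihydropyranyl group | [Li+].[O-]C(C1=CCCC(C)(C)O1)=[Cr](=C=O)(=C=O)(=C=O)(=C=O)=C=O | intermediate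
21 | pentacarbonyl[(6,6-dimethyl-5,6-dihydro-4H-pyran-2-yl)(methoxy)methylidene]chromium | COC(C1=CCCC(C)(C)O1)=[Cr](=C=O)(=C=O)(=C=O)(=C=O)=C=O | intermediate
22 | tricarbonylchromium complex of 23, η6-bound to ring D | COc1cc(-c2c(SC)oc3c(CC=C(C)C)c(OCOC)c4CCC(C)(C)Oc4c3c2=O)c(O)c2CCC(C)(C)Oc12.O=C=[Cr](=C=O)=C=O | intermediate
23 | 2'-hydroxy-5'-methoxy isoflavone: ring A chromone with 7-(methoxymethoxy), 2-(methylsulfanyl) and 3-(5-hydroxy-8-methoxy-2,2-dimethyl-3,4-dihydro-2H-chromen-6-yl) | COc1cc(-c2c(SC)oc3c(CC=C(C)C)c(OCOC)c4CCC(C)(C)Oc4c3c2=O)c(O)c2CCC(C)(C)Oc12 | intermediate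
24 | ring D quinone: ring A chromone with 7-(methoxymethoxy), 2-(methylsulfanyl) and 3-(2,2-dimethyl-5,8-dioxo-3,4,5,8-tetrahydro-2H-chromen-6-yl) | CSc1oc2c(CC=C(C)C)c(OCOC)c3CCC(C)(C)Oc3c2c(=O)c1C1=CC(=O)C2=C(CCC(C)(C)O2)C1=O | intermediate
25 | ring D hydroquinone: 3-(5,8-dihydroxy-2,2-dimethyl-3,4-dihydro-2H-chromen-6-yl) analogue of 24 | CSc1oc2c(CC=C(C)C)c(OCOC)c3CCC(C)(C)Oc3c2c(=O)c1-c1cc(O)c2OC(C)(C)CCc2c1O | intermediate
26 | 7-O-methoxymethyl ether of the target (furan oxygen joins C2 and C2') | CC(C)=CCc1c(OCOC)c2c(c3c(=O)c4c(oc13)oc1c3c(c(O)cc14)OC(C)(C)CC3)OC(C)(C)CC2 | intermediate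
27 | CNP0081329.0: 7,5'-dihydroxy-8-prenyl coumaronochromone with 2,2-dimethyldihydropyran rings at C5(O)/C6 and C4'(O)/C3' | CC(C)=CCc1c(O)c2c(c3c(=O)c4c(oc13)oc1c3c(c(O)cc14)OC(C)(C)CC3)OC(C)(C)CC2 | target

Total step count: 16. Longest linear sequence: 14 steps (steps 1 to 10, then 13 to 16); steps 11 and 12 form the carbene branch.

Steps most likely to fail

Step 13. The alkyne may insert the wrong way round, or the vinylcarbene and ketene intermediates may be diverted by five-ring formation, by capture through the C4 carbonyl oxygen or by sulfur coordination to chromium, so that little benzannulation product forms. The fallback sets out from 11 and comes back at 24; it brings ring D in as a finished arene. 2,5-Dimethoxyphenol is O-alkylated with 3-chloro-3-methylbut-1-yne (K2CO3, KI, CuI cat., acetone) to 2-[(2-methylbut-3-yn-2-yl)oxy]-1,4-dimethoxybenzene F1. Heating in N,N-diethylaniline at 190 °C should give, by propargyl Claisen rearrangement and oxa-6π closure, 5,8-dimethoxy-2,2-dimethyl-2H-chromene F2. Hydrogenation (H2, Pd/C) gives 5,8-dimethoxy-2,2-dimethylchromane F3. NBS in MeCN brominates C6, which is ortho to the 5-methoxy group and para to the ring oxygen, giving 6-bromo-5,8-dimethoxy-2,2-dimethylchromane F4. Bromine–lithium exchange (n-BuLi, THF, −78 °C), B(Oi-Pr)3 and aqueous work-up give (5,8-dimethoxy-2,2-dimethylchroman-6-yl)boronic acid F5. Suzuki–Miyaura coupling of F5 with 11 (Pd(dppf)Cl2, K3PO4, dioxane, 80 °C) gives the 2',5'-dimethoxy-2-(methylsulfanyl)isoflavone F6. (NH4)2Ce(NO3)6 in aqueous MeCN then demethylates the 1,4-dimethoxyarene oxidatively to quinone 24.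

Step 14. The oxidant may also attack the sulfide, the prenyl alkene or the electron-rich ring A, or its acidity may remove the MOM group. The fallback sets out from 23 and comes back at 26; it avoids the quinone altogether. K2CO3 in DMF at 50 °C first closes the furan by displacement of methylsulfanyl, giving the 5'-O-methyl ether of 26 F7. Sodium ethanethiolate in DMF at 100–110 °C then cleaves the aryl methyl ether by SN2 attack at the methyl carbon. The MOM acetal, the prenyl group and both dihydropyrans should be inert to thiolate. A brief K2CO3 treatment on work-up would reclose any furan opened by reversible thiolate addition at C2, giving 26.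

Step 4. Alkylation on phenolate oxygen or a second alkylation at C6 (dearomatization) may compete with nuclear C-prenylation. The fallback sets out from 5 and comes back at 7; it delivers the prenyl group by a sigmatropic shift. The free C5 hydroxyl is alkylated with 2-methylbut-3-yn-2-yl trifluoroacetate (DBU, CuCl2 cat., MeCN, 0 °C) to 1-{7-hydroxy-2,2-dimethyl-5-[(2-methylbut-3-yn-2-yl)oxy]-3,4-dihydro-2H-chromen-8-yl}ethanone F8. Semihydrogenation (H2, Pd/CaCO3 poisoned with Pb(OAc)2, quinoline, EtOAc) gives the 1,1-dimethylallyl ether 1-{7-hydroxy-2,2-dimethyl-5-[(2-methylbut-3-en-2-yl)oxy]-3,4-dihydro-2H-chromen-8-yl}ethanone F9. Heating in toluene at 110 °C should effect aromatic Claisen rearrangement to C6, the only free ortho position, placing a normal prenyl group there and regenerating the phenol as 7.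

Further compounds
F1 | step 13 | 2-[(2-methylbut-3-yn-2-yl)oxy]-1,4-dimethoxybenzene | COc1ccc(OC)c(OC(C)(C)C#C)c1
F2 | step 13 | 5,8-dimethoxy-2,2-dimethyl-2H-chromene | COc1ccc(OC)c2OC(C)(C)C=Cc12
F3 | step 13 | 5,8-dimethoxy-2,2-dimethylchromane | COc1ccc(OC)c2OC(C)(C)CCc12
F4 | step 13 | 6-bromo-5,8-dimethoxy-2,2-dimethylchromane | COc1cc(Br)c(OC)c2CCC(C)(C)Oc12
F5 | step 13 | (5,8-dimethoxy-2,2-dimethylchroman-6-yl)boronic acid | COc1cc(B(O)O)c(OC)c2CCC(C)(C)Oc12
F6 | step 13 | 2',5'-dimethoxy analogue of 23 | COc1cc(-c2c(SC)oc3c(CC=C(C)C)c(OCOC)c4CCC(C)(C)Oc4c3c2=O)c(OC)c2CCC(C)(C)Oc12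
F7 | step 14 | 5'-O-methyl ether of 26 | CC(C)=CCc1c(OCOC)c2c(c3c(=O)c4c(oc13)oc1c3c(c(OC)cc14)OC(C)(C)CC3)OC(C)(C)CC2
F8 | step 4 | 1-{7-hydroxy-2,2-dimethyl-5-[(2-methylbut-3-yn-2-yl)oxy]-3,4-dihydro-2H-chromen-8-yl}ethanone | CC(=O)c1c(O)cc(OC(C)(C)C#C)c2CCC(C)(C)Oc12
F9 | step 4 | 1-{7-hydroxy-2,2-dimethyl-5-[(2-methylbut-3-en-2-yl)oxy]-3,4-dihydro-2H-chromen-8-yl}ethanone | CC(=O)c1c(O)cc(OC(C)(C)C=C)c2CCC(C)(C)Oc12
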